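The 5,6-dihydro-2H-pyran-2-one ring is cut at C2–C3 and C5–C6, so that ring carbons C3–C5 come from one propargyl unit that is nucleophilic at both ends. The feature exploited is the 1,5-relationship of the ring oxygen on C6 and the carboxyl carbon C2 across the C3=C4 unsaturation. In one flask the fully functionalised (E)-enal (acetate and acetonide in place), an allenylboronate and CO2 are joined: a chiral phosphoric acid sets C6 while C5–C6 forms, and C–H carboxylation of the new alkyne forms C2–C3. Semi-hydrogenation then lets the ring close. The enal is built from a commercial statin side-chain aldehyde that supplies the syn-diol.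

Key step: step 7

Assumption: the sense of induction is taken from simple aldehydes — the allylborane from (+)-Ipc2BOMe adds to the Re face of RCH2CHO and the (S)-configured phosphoric acid sends the allenylboronate to the Si face of an enal; if either sense were reversed, the enantiomeric controller would be used.

Step 1
Reactants: 1 tert-butyl 2-[(4R,6S)-6-formyl-2,2-dimethyl-1,3-dioxan-4-yl]acetate; 2 benzyltriphenylphosphonium chloride
Product: 4 tert-butyl 2-[(4R,6S)-2,2-dimethyl-6-(2-phenylethenyl)-1,3-dioxan-4-yl]acetate (E/Z mixture), via benzylidenetriphenylphosphorane 3 (not isolated)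
Conditions: 2, NaN(SiMe3)2, THF, 0 °C; then 1, −78 °C to rt
Reagents that add atoms: none
Why: Wittig olefination with a semi-stabilised ylide; the alkene geometry is irrelevant because step 2 saturates it, and the cis-4,6-disubstituted dioxane is the thermodynamically preferred diastereomer, so the α-oxygenated centre should be retained.

Step 2
Reactants: 4 tert-butyl 2-[(4R,6S)-2,2-dimethyl-6-(2-phenylethenyl)-1,3-dioxan-4-yl]acetate (E/Z mixture)
Product: 5 tert-butyl 2-[(4R,6R)-2,2-dimethyl-6-(2-phenylethyl)-1,3-dioxan-4-yl]acetate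
Conditions: H2 (1 atm), 10% Pd/C, EtOAc, rt
Reagents that add atoms: none
Why: Heterogeneous catalytic hydrogenation converts both alkene isomers to the same phenethyl compound without touching a stereocentre; a neutral, non-protic solvent should keep hydrogenolysis of the allylic C–O bond in check.

Step 3
Reactants: 5 tert-butyl 2-[(4R,6R)-2,2-dimethyl-6-(2-phenylethyl)-1,3-dioxan-4-yl]acetate
Product: 6 2-[(4R,6R)-2,2-dimethyl-6-(2-phenylethyl)-1,3-dioxan-4-yl]acetaldehyde
Conditions: i-Bu2AlH (1.1 equiv), CH2Cl2, −78 °C; then MeOH, aq. potassium sodium tartrate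
Reagents that add atoms: none
Why: Partial reduction of an ester with i-Bu2AlH; the tetrahedral aluminium hemiacetal of a tert-butyl ester should persist at −78 °C and release the aldehyde only on work-up.

Step 4
Reactants: 6 2-[(4R,6R)-2,2-dimethyl-6-(2-phenylethyl)-1,3-dioxan-4-yl]acetaldehyde
Product: 7 (2R)-1-[(4S,6R)-2,2-dimethyl-6-(2-phenylethyl)-1,3-dioxan-4-yl]pent-4-en-2-ol
Conditions: (+)-Ipc2BOMe, CH2=CHCH2MgBr, Et2O, −78 °C to rt; then 6, −78 °C; then NaOH, H2O2, 0 °C to rt
Reagents that add atoms: allylmagnesium bromide, C=CC[Mg]Br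
Why: Brown allylation through a closed chair transition state; the B-allyldiisopinocampheylborane made from (+)-Ipc2BOMe should add to the Re face and set the new carbinol centre (R), 1,3-anti to the dioxane oxygen, under reagent control.

Step 5
Reactants: 7 (2R)-1-[(4S,6R)-2,2-dimethyl-6-(2-phenylethyl)-1,3-dioxan-4-yl]pent-4-en-2-ol
Product: 8 (2R)-1-[(4R,6R)-2,2-dimethyl-6-(2-phenylethyl)-1,3-dioxan-4-yl]pent-4-en-2-yl acetate
Conditions: Ac2O, Et3N, DMAP (cat.), CH2Cl2, 0 °C to rt
Reagents that add atoms: acetic anhydride, CC(=O)OC(C)=O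
Why: DMAP-catalysed O-acylation of the only free hydroxyl, with retention at the carbinol carbon, places the acetate of the target before the other two oxygens are ever unmasked.

Step 6
Reactants: 8 (2R)-1-[(4R,6R)-2,2-dimethyl-6-(2-phenylethyl)-1,3-dioxan-4-yl]pent-4-en-2-yl acetate; 9 (E)-but-2-enal
Product: 10 (2E,5R)-5-acetoxy-6-[(4R,6R)-2,2-dimethyl-6-(2-phenylethyl)-1,3-dioxan-4-yl]hex-2-enal
Conditions: second-generation Hoveyda–Grubbs catalyst [RuCl2(H2IMes)(=CH-C6H4-2-O-i-Pr)] (5 mol%), 9 (5 equiv), CH2Cl2, 40 °C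
Reagents that add atoms: none
Why: Olefin cross-metathesis of a terminal alkene with an excess of an electron-poor enal should be selective for the cross product and give the conjugated (E)-enal under thermodynamic control, with propene lost.

Step 7
Reactants: 10 (2E,5R)-5-acetoxy-6-[(4R,6R)-2,2-dimethyl-6-(2-phenylethyl)-1,3-dioxan-4-yl]hex-2-enal; 11 allenylboronic acid pinacol ester; 12 carbon dioxide
Product: 14 (5S,6E,9R)-9-acetoxy-10-[(4R,6R)-2,2-dimethyl-6-(2-phenylethyl)-1,3-dioxan-4-yl]-5-hydroxydec-6-en-2-ynoic acid, via pinacol borate 13 (not isolated)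
Conditions: 11 (1.5 equiv), (S)-3,3′-bis(2,4,6-triisopropylphenyl)-1,1′-binaphthyl-2,2′-diyl hydrogen phosphate [(S)-TRIP] (10 mol%), 4 Å MS, toluene, −20 °C; then DMF, Cs2CO3 (2 equiv), AgI (5 mol%), CO2 (1 atm), 40 °C; then cold 0.5 M HCl to pH 3
Reagents that add atoms: none
Why: The chiral phosphoric acid hydrogen-bonds to a pinacol oxygen of 11 and to the formyl C–H of 10, so the allenylboronate adds through a closed six-membered chair transition state with SE2′ transposition, which forms C5–C6 as a propargyl (not allenyl) carbinol and leaves the oxygen masked as its pinacol borate 13; the terminal C–H of 13 is then metalated by AgI/Cs2CO3 and the silver acetylide inserts CO2, which forms C2–C3. The closest known reaction types are the phosphoric-acid-catalysed asymmetric propargylation of aldehydes with allenylboronates and the silver-catalysed C–H carboxylation of terminal alkynes with CO2, run here one after the other in one flask. No ring is closed in this step; the product carries O1 and C2 in the 1,5-relationship that closes the ring in step 8 by 6-exo-trig lactonisation. The new stereocentre C6 is set by the catalyst alone (Si-face attack under the (S)-acid), since the nearest resident stereocentre is four atoms away. The step needs 1,2- over 1,4-addition to the enal (secured by the closed boron–oxygen transition state), C- over O-carboxylation (secured by the borate mask and the reversibility of carbonate formation), and survival of the acetate and acetonide (secured by the absence of strong base and of aqueous acid until a brief cold work-up).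

Step 8
Reactants: 14 (5S,6E,9R)-9-acetoxy-10-[(4R,6R)-2,2-dimethyl-6-(2-phenylethyl)-1,3-dioxan-4-yl]-5-hydroxydec-6-en-2-ynoic acid
Product: 17 (1E,4R,6R,8R)-6,8-dihydroxy-1-[(2S)-6-oxo-3,6-dihydro-2H-pyran-2-yl]-10-phenyldec-1-en-4-yl acetate (target), via (Z)-hydroxy acid 15 (not isolated), via lactone acetonide 16 (not isolated)
Conditions: H2 (1 atm), Pd/CaCO3 poisoned with Pb(OAc)2 (Lindlar catalyst), quinoline, EtOAc, rt; filter; then AcOH/H2O (4:1), 40 °C
Reagents that add atoms: none
Why: Lindlar semi-hydrogenation adds H2 syn to the ynoic acid only, the (Z)-5-hydroxy-2-enoic acid 15 lactonises (6-exo-trig, no stereocentre touched) to 16, and aqueous acetic acid then hydrolyses the acetonide under conditions mild enough that the acetate should not migrate and the allylic lactone C–O bond should not ionise.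

Compound list
1 | tert-butyl 2-[(4R,6S)-6-formyl-2,2-dimethyl-1,3-dioxan-4-yl]acetate (commercial statin side-chain aldehyde; supplies both carbinol centres of the syn-diol) | CC(C)(C)OC(=O)C[C@H]1C[C@@H](C=O)OC(C)(C)O1 | starting material
2 | benzyltriphenylphosphonium chloride | [Cl-].c1ccccc1C[P+](c1ccccc1)(c1ccccc1)c1ccccc1 | starting material
3 | benzylidenetriphenylphosphorane | C(=P(c1ccccc1)(c1ccccc1)c1ccccc1)c1ccccc1 | intermediate (not isolated)
4 | tert-butyl 2-[(4R,6S)-2,2-dimethyl-6-(2-phenylethenyl)-1,3-dioxan-4-yl]acetate, E/Z mixture at the styryl double bond | CC(C)(C)OC(=O)C[C@H]1C[C@@H](C=Cc2ccccc2)OC(C)(C)O1 | intermediate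
5 | tert-butyl 2-[(4R,6R)-2,2-dimethyl-6-(2-phenylethyl)-1,3-dioxan-4-yl]acetate | CC(C)(C)OC(=O)C[C@H]1C[C@@H](CCc2ccccc2)OC(C)(C)O1 | intermediate
6 | 2-[(4R,6R)-2,2-dimethyl-6-(2-phenylethyl)-1,3-dioxan-4-yl]acetaldehyde | O=CC[C@H]1C[C@@H](CCc2ccccc2)OC(C)(C)O1 | intermediate
7 | (2R)-1-[(4S,6R)-2,2-dimethyl-6-(2-phenylethyl)-1,3-dioxan-4-yl]pent-4-en-2-ol | C=CC[C@@H](O)C[C@H]1C[C@@H](CCc2ccccc2)OC(C)(C)O1 | intermediate
8 | (2R)-1-[(4R,6R)-2,2-dimethyl-6-(2-phenylethyl)-1,3-dioxan-4-yl]pent-4-en-2-yl acetate | CC(=O)O[C@H](CC=C)C[C@H]1C[C@@H](CCc2ccccc2)OC(C)(C)O1 | intermediate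
9 | (E)-but-2-enal (crotonaldehyde) | C/C=C/C=O | starting material
10 | (2E,5R)-5-acetoxy-6-[(4R,6R)-2,2-dimethyl-6-(2-phenylethyl)-1,3-dioxan-4-yl]hex-2-enal | CC(=O)O[C@H](C/C=C/C=O)C[C@H]1C[C@@H](CCc2ccccc2)OC(C)(C)O1 | intermediate
11 | allenylboronic acid pinacol ester (4,4,5,5-tetramethyl-2-(propa-1,2-dien-1-yl)-1,3,2-dioxaborolane) | C=C=CB1OC(C)(C)C(C)(C)O1 | starting material
12 | carbon dioxide | O=C=O | starting material
13 | (2R,4E,6S)-1-[(4R,6R)-2,2-dimethyl-6-(2-phenylethyl)-1,3-dioxan-4-yl]-6-[(4,4,5,5-tetramethyl-1,3,2-dioxaborolan-2-yl)oxy]non-4-en-8-yn-2-yl acetate | CC(=O)O[C@H](C/C=C/[C@@H](OB3OC(C)(C)C(C)(C)O3)CC#C)C[C@H]1C[C@@H](CCc2ccccc2)OC(C)(C)O1 | intermediate (not isolated)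
14 | (5S,6E,9R)-9-acetoxy-10-[(4R,6R)-2,2-dimethyl-6-(2-phenylethyl)-1,3-dioxan-4-yl]-5-hydroxydec-6-en-2-ynoic acid | CC(=O)O[C@H](C/C=C/[C@@H](O)CC#CC(=O)O)C[C@H]1C[C@@H](CCc2ccccc2)OC(C)(C)O1 | intermediate
15 | (2Z,5S,6E,9R)-9-acetoxy-10-[(4R,6R)-2,2-dimethyl-6-(2-phenylethyl)-1,3-dioxan-4-yl]-5-hydroxydeca-2,6-dienoic acid | CC(=O)O[C@H](C/C=C/[C@@H](O)C/C=C\C(=O)O)C[C@H]1C[C@@H](CCc2ccccc2)OC(C)(C)O1 | intermediate (not isolated)
16 | (2R,4E)-1-[(4R,6R)-2,2-dimethyl-6-(2-phenylethyl)-1,3-dioxan-4-yl]-5-[(2S)-6-oxo-3,6-dihydro-2H-pyran-2-yl]pent-4-en-2-yl acetate | CC(=O)O[C@H](C/C=C/[C@@H]1CC=CC(=O)O1)C[C@H]2C[C@@H](CCc3ccccc3)OC(C)(C)O2 | intermediate (not isolated)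
17 | (1E,4R,6R,8R)-6,8-dihydroxy-1-[(2S)-6-oxo-3,6-dihydro-2H-pyran-2-yl]-10-phenyldec-1-en-4-yl acetate | CC(=O)O[C@H](C/C=C/[C@@H]1CC=CC(=O)O1)C[C@H](O)C[C@H](O)CCc1ccccc1 | target

Total step count: 8. Longest linear sequence: 8 steps (1 to 17; the route is fully linear).

Steps most likely to fail

Step 7. The risks are poor facial selectivity in the propargylation of an aliphatic enal, and a stalled or misdirected carboxylation (carboxylative cyclisation of the oxygen onto the alkyne, or loss of CO2 from the alkynoate on work-up). The fallback sets out from 10 and builds the ring by metathesis instead. Brown allylation of 10 with the B-allyldiisopinocampheylborane made from (−)-Ipc2BOMe and CH2=CHCH2MgBr (Et2O, −78 °C, Si-face addition, ethanolamine work-up to spare the acetate) should give (4S,5E,8R)-9-[(4R,6R)-2,2-dimethyl-6-(2-phenylethyl)-1,3-dioxan-4-yl]-4-hydroxynona-1,5-dien-8-yl acetate F1. Acylation with acryloyl chloride and i-Pr2NEt in CH2Cl2 at 0 °C should give (4S,5E,8R)-8-acetoxy-9-[(4R,6R)-2,2-dimethyl-6-(2-phenylethyl)-1,3-dioxan-4-yl]nona-1,5-dien-4-yl prop-2-enoate F2. Ring-closing metathesis with second-generation Grubbs catalyst [RuCl2(H2IMes)(PCy3)(=CHPh)] in CH2Cl2 at 40 °C then comes back to the route at 16, which is isolated and taken to 17 with AcOH/H2O as in the second half of step 8.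

Step 8. The risks are over-reduction or double-bond isomerisation while the free acid is hydrogenated, and migration of the acetyl group to a neighbouring hydroxyl during the acidic acetonide cleavage. The fallback sets out from 14 and separates the three events. Esterification with MeI and KHCO3 in DMF should give methyl (5S,6E,9R)-9-acetoxy-10-[(4R,6R)-2,2-dimethyl-6-(2-phenylethyl)-1,3-dioxan-4-yl]-5-hydroxydec-6-en-2-ynoate F3. Reduction with Zn dust activated with Cu(OAc)2 and AgNO3 in MeOH/H2O (a metal-mediated cis-semi-reduction that cannot over-reduce) should give methyl (2Z,5S,6E,9R)-9-acetoxy-10-[(4R,6R)-2,2-dimethyl-6-(2-phenylethyl)-1,3-dioxan-4-yl]-5-hydroxydeca-2,6-dienoate F4. Catalytic pyridinium p-toluenesulfonate in CH2Cl2 then lactonises F4 and comes back to the route at 16, which is isolated and deacetonised in a separate, shorter exposure to AcOH/H2O at rt to reach 17.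

Step 3. The risk is over-reduction, the aluminium hemiacetal collapsing before the quench so that the primary alcohol forms. The fallback sets out from 5 and accepts the over-reduction. LiAlH4 in THF at 0 °C should give 2-[(4S,6R)-2,2-dimethyl-6-(2-phenylethyl)-1,3-dioxan-4-yl]ethan-1-ol F5, and oxidation with Dess–Martin periodinane and NaHCO3 in CH2Cl2 comes back to the route at 6.

Further compounds
F1 | step 7 | (4S,5E,8R)-9-[(4R,6R)-2,2-dimethyl-6-(2-phenylethyl)-1,3-dioxan-4-yl]-4-hydroxynona-1,5-dien-8-yl acetate | CC(=O)O[C@H](C/C=C/[C@@H](O)CC=C)C[C@H]1C[C@@H](CCc2ccccc2)OC(C)(C)O1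
F2 | step 7 | (4S,5E,8R)-8-acetoxy-9-[(4R,6R)-2,2-dimethyl-6-(2-phenylethyl)-1,3-dioxan-4-yl]nona-1,5-dien-4-yl prop-2-enoate | CC(=O)O[C@H](C/C=C/[C@@H](OC(=O)C=C)CC=C)C[C@H]1C[C@@H](CCc2ccccc2)OC(C)(C)O1
F3 | step 8 | methyl (5S,6E,9R)-9-acetoxy-10-[(4R,6R)-2,2-dimethyl-6-(2-phenylethyl)-1,3-dioxan-4-yl]-5-hydroxydec-6-en-2-ynoate | CC(=O)O[C@H](C/C=C/[C@@H](O)CC#CC(=O)OC)C[C@H]1C[C@@H](CCc2ccccc2)OC(C)(C)O1
F4 | step 8 | methyl (2Z,5S,6E,9R)-9-acetoxy-10-[(4R,6R)-2,2-dimethyl-6-(2-phenylethyl)-1,3-dioxan-4-yl]-5-hydroxydeca-2,6-dienoate | CC(=O)O[C@H](C/C=C/[C@@H](O)C/C=C\C(=O)OC)C[C@H]1C[C@@H](CCc2ccccc2)OC(C)(C)O1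
F5 | step 3 | 2-[(4S,6R)-2,2-dimethyl-6-(2-phenylethyl)-1,3-dioxan-4-yl]ethan-1-ol | OCC[C@H]1C[C@@H](CCc2ccccc2)OC(C)(C)O1
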